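**Plan**
- **Cuts** (quinone numbering: C1=O, C2 side chain, C3 Me, C4=O, C5 Me, C6 Me). The quinone is first taken back to its hydroquinone. Ring bond C1–C2 is then cut and C1 re-joined to C4, which shrinks the six-membered ring to a 4-alkenyl-4-hydroxy-2,3-dimethylcyclobutenone. Next come bond C4–C3 (alkenyllithium + 3,4-dimethylcyclobutenedione) and the bond between C1' of the chain and the future C2 (propyne + C1' electrophile).
- **Enabling feature.** Ring atoms C4(O)–C5(Me)=C6(Me)–C1(O) are a masked squarate-type four-membered ring, and C3(Me)=C2(chain) is a masked trisubstituted alkene. The para pair of oxygens is what electrocyclic opening of the cyclobutenone and 6π reclosure delivers. The mirror symmetry of the dimethyl-dioxo half cancels all regiochemistry.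
- **Forward order.** Phytol → epoxy alcohol → 1,3-diol → oxetane (temporary ring) → propyne opening → alkenyl iodide. Separately, squarate ester → dimethylcyclobutenedione. The two are joined at C4–C3, the four-ring is expanded to the six-ring (the only ring of the target), and the product is oxidised to the quinone.
- **Stereochemistry.** C7' and C11' come from natural phytol. C3' is set by asymmetric epoxidation of the phytol alkene, and its C–O bond is never broken afterwards. The carbinol centre of the cyclobutenone is sacrificial.

Key step: step 9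

Assumption: commercial natural-source phytol is taken as the single (2E,7R,11R) isomer, and the carbinol carbon of the cyclobutenone adduct is left undefined because it becomes sp2 in the ring expansion.

**Step 1**
Reactants: 1 (2E,7R,11R)-phytol
Product: 2 (2R,3R,7R,11R)-2,3-epoxyphytol = [(2R,3R)-3-methyl-3-[(4R,8R)-4,8,12-trimethyltridecyl]oxiran-2-yl]methanol
Conditions: Ti(OiPr)4 (cat), D-(−)-DIPT (cat), TBHP (decane), 4 Å MS, CH2Cl2, −20 °C
Reagents that add atoms: tert-butyl hydroperoxide CC(C)(C)OO
Why: Katsuki–Sharpless asymmetric epoxidation of an (E)-3-methyl primary allylic alcohol, a best-case substrate class, in which the D-(−)-tartrate–titanium complex binds the hydroxyl group and delivers oxygen to one alkene face so that C2 and C3 are both set as R (the mirror image of the 2S,3S outcome that L-(+)-tartrate gives with geraniol-type alcohols), the remote C7 and C11 centres having no influence.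

**Step 2**
Reactants: 2 (2R,3R,7R,11R)-2,3-epoxyphytol
Product: 3 (3R,7R,11R)-3,7,11,15-tetramethylhexadecane-1,3-diol
Conditions: LiAlH4, THF, 0 °C → rt; aqueous NaOH work-up
Reagents that add atoms: none
Why: Regioselective hydride opening of a 2,3-epoxy alcohol (SN2 at the secondary C2, delivered from the C1 alkoxyaluminate and away from the fully substituted C3) gives the 1,3-diol, so the C3–O bond is never touched and the R configuration of the new tertiary carbinol is that of the epoxide.

**Step 3**
Reactants: 3 (3R,7R,11R)-3,7,11,15-tetramethylhexadecane-1,3-diol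
Product: 5 (2R)-2-methyl-2-[(4R,8R)-4,8,12-trimethyltridecyl]oxetane, via primary monotosylate 4 (not isolated)
Conditions: n-BuLi (1.0 equiv), THF, 0 °C; TsCl (1.0 equiv), 0 °C; then KOt-Bu (1.2 equiv), 0 → 40 °C
Reagents that add atoms: none
Why: Selective sulfonylation of the primary alkoxide followed by intramolecular Williamson etherification (4-exo-tet) by the tertiary alkoxide builds a temporary oxetane ring that both activates C1 by strain and masks the carbinol, and since only the O–H and the C1–O bonds change the quaternary centre stays R.

**Step 4**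
Reactants: 5 (2R)-2-methyl-2-[(4R,8R)-4,8,12-trimethyltridecyl]oxetane; 6 propyne
Product: 8 (6R,10R,14R)-6,10,14,18-tetramethylnonadec-2-yn-6-ol, via 1-propynyllithium 7 (not isolated)
Conditions: 6, n-BuLi, THF, −78 °C; BF3·OEt2; then 5, −78 °C; aq NH4Cl
Reagents that add atoms: none
Why: BF3-promoted SN2 opening of an oxetane by a lithium acetylide at low temperature takes place at the unhindered CH2–O carbon rather than at the quaternary one, so the three-carbon unit is attached at C1, the temporary ring is removed and the tertiary alcohol is released with its C–O bond intact.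

**Step 5**
Reactants: 8 (6R,10R,14R)-6,10,14,18-tetramethylnonadec-2-yn-6-ol
Product: 10 (2E,6R,10R,14R)-2-iodo-6,10,14,18-tetramethylnonadec-2-en-6-ol, via O-zirconated alkenylzirconocene chloride 9 (not isolated)
Conditions: Cp2Zr(H)Cl (2.4 equiv), THF, rt → 40 °C, dark; then I2, 0 °C; aq NaHCO3/Na2S2O3
Reagents that add atoms: iodine II
Why: Hydrozirconation with the Schwartz reagent is a syn addition that, under equilibration by the excess hydride, places zirconium on the less hindered methyl-bearing alkyne carbon (the first equivalent being parked on the tertiary hydroxyl as its zirconium alkoxide), iodinolysis proceeds with retention to the E iodide, and any 3-iodo regioisomer can be carried along because both isomers end in the same hydroquinone in step 9.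

**Step 6**
Reactants: 11 diisopropyl squarate (3,4-diisopropoxycyclobut-3-ene-1,2-dione)
Product: 13 2,3-diisopropoxy-4-methyl-4-(trimethylsilyloxy)cyclobut-2-en-1-one (racemic), via lithium alkoxide adduct 12 (not isolated)
Conditions: MeLi (1.05 equiv), THF, −78 °C; then TMSCl, −78 °C → rt
Reagents that add atoms: methyllithium [Li]C; chlorotrimethylsilane C[Si](C)(C)Cl
Why: 1,2-Addition of an organolithium to one carbonyl group of a squarate ester is faster than attack on the vinylogous ester positions, and trapping the tertiary alkoxide in the flask as its silyl ether leaves the second carbonyl group free for the next addition (the new centre is racemic and is erased in step 7).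

**Step 7**
Reactants: 13 2,3-diisopropoxy-4-methyl-4-(trimethylsilyloxy)cyclobut-2-en-1-one
Product: 15 3,4-dimethylcyclobut-3-ene-1,2-dione, via second lithium alkoxide adduct 14 (not isolated)
Conditions: MeLi (1.1 equiv), THF, −78 °C; then 2 M aq HCl, CH2Cl2/THF, rt
Reagents that add atoms: methyllithium [Li]C; water O
Why: A second 1,2-addition to the remaining vinylogous-ester carbonyl followed by acid treatment triggers two successive Stork–Danheiser-type transpositions, each ionisation of a tertiary C–O bond being assisted by the isopropoxy group at the far end of the allyl system and each oxocarbenium ion being hydrolysed to a carbonyl group, which leaves the two methyl groups on adjacent alkene carbons of the cyclobutenedione.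

**Step 8**
Reactants: 10 (2E,6R,10R,14R)-2-iodo-6,10,14,18-tetramethylnonadec-2-en-6-ol; 15 3,4-dimethylcyclobut-3-ene-1,2-dione
Product: 17 4-hydroxy-4-[(2E,6R,10R,14R)-6-hydroxy-6,10,14,18-tetramethylnonadec-2-en-2-yl]-2,3-dimethylcyclobut-2-en-1-one (both C4 epimers), via dilithiated alkenyllithium alkoxide 16 (not isolated)
Conditions: 10, t-BuLi (3.1 equiv), Et2O, −78 °C; cannulated into 15 (1.3 equiv), THF, −78 °C; aq NH4Cl
Reagents that add atoms: none
Why: Iodine–lithium exchange on an alkenyl iodide proceeds with retention of geometry beside the lithium alkoxide, and 1,2-addition of alkenyllithium reagents to cyclobutenediones at −78 °C with inverse addition stops after one carbonyl group, where the symmetry of 15 removes any regiochemical choice and the new carbinol centre may be a mixture because it is destroyed in step 9.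

**Step 9**
Reactants: 17 4-hydroxy-4-[(2E,6R,10R,14R)-6-hydroxy-6,10,14,18-tetramethylnonadec-2-en-2-yl]-2,3-dimethylcyclobut-2-en-1-one
Product: 20 2-[(3R,7R,11R)-3-hydroxy-3,7,11,15-tetramethylhexadecyl]-3,5,6-trimethylbenzene-1,4-diol (α-tocopherylhydroquinone), via hydroxy dienylketene 18 (not isolated), via 6H-cyclohexa-2,4-dienone 19 (not isolated)
Conditions: degassed p-xylene (high dilution), 138 °C, Ar, base-washed glassware
Reagents that add atoms: none
Why: Heating opens the strained four-membered ring of 17 by a conrotatory 4π electrocyclic cleavage of the C1–C4 bond, and the donor hydroxyl on C4 rotates outward (torquoselectivity), so the alkenyl group turns inward and dienylketene 18 forms with its ketene carbon and alkene terminus within bonding distance. A thermal disrotatory 6π electrocyclization then joins the ketene carbon to the chain-bearing alkene carbon (the only ring closed, a six-membered carbocycle) to give dienone 19, whose tautomerization to the aromatic hydroquinone 20 makes the net two-carbon ring expansion irreversible. The closest known reaction type is the Liebeskind–Moore rearrangement of 4-alkenyl- and 4-aryl-4-hydroxycyclobutenones to hydroquinones. No stereocentre is created that survives, since the carbinol carbon of 17 and the transient sp3 carbon of 19 both become sp2, while the three side-chain centres are remote from the π system and untouched under neutral thermal conditions. The step needs outward rotation of the hydroxyl group, which the donor substituent effect secures, and 6π closure faster than capture of the ketene by a hydroxyl group, which high dilution and the ten-membered ring that the internal tertiary alcohol would have to form secure. Regiochemistry needs no control, because the dimethyl-substituted C4 unit is symmetric and either placement of methyl and side chain on the two alkene carbons leads to the same hexasubstituted ring.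

**Step 10**
Reactants: 20 α-tocopherylhydroquinone
Product: 21 (3'R,7'R,11'R)-α-tocopherylquinone = 2-[(3R,7R,11R)-3-hydroxy-3,7,11,15-tetramethylhexadecyl]-3,5,6-trimethylcyclohexa-2,5-diene-1,4-dione
Conditions: Ag2O (2 equiv), Et2O, rt, dark
Reagents that add atoms: none
Why: Two-electron oxidation of a hydroquinone to the p-benzoquinone with silver(I) oxide is fast under neutral aprotic conditions, which avoids the acid that could close the tertiary alcohol onto the ring, and no stereocentre is involved.

**Compound list**
1 | (2E,7R,11R)-phytol | OC/C=C(\C)CCC[C@H](C)CCC[C@H](C)CCCC(C)C | starting material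
2 | (2R,3R,7R,11R)-2,3-epoxyphytol | OC[C@H]1O[C@]1(C)CCC[C@H](C)CCC[C@H](C)CCCC(C)C | intermediate
3 | (3R,7R,11R)-3,7,11,15-tetramethylhexadecane-1,3-diol | OCC[C@](C)(O)CCC[C@H](C)CCC[C@H](C)CCCC(C)C | intermediate
4 | (3R,7R,11R)-3-hydroxy-3,7,11,15-tetramethylhexadecyl 4-methylbenzenesulfonate | Cc1ccc(cc1)S(=O)(=O)OCC[C@](C)(O)CCC[C@H](C)CCC[C@H](C)CCCC(C)C | intermediate
5 | (2R)-2-methyl-2-[(4R,8R)-4,8,12-trimethyltridecyl]oxetane | C1C[C@](C)(O1)CCC[C@H](C)CCC[C@H](C)CCCC(C)C | intermediate
6 | propyne | CC#C | starting material
7 | 1-propynyllithium | [Li]C#CC | intermediate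
8 | (6R,10R,14R)-6,10,14,18-tetramethylnonadec-2-yn-6-ol | CC#CCC[C@](C)(O)CCC[C@H](C)CCC[C@H](C)CCCC(C)C | intermediate
9 | (E)-alkenylzirconocene chloride of 8, Zr on C2, tertiary oxygen carried as zirconocene chloride alkoxide | C/C(=C\CC[C@](C)(O[Zr](Cl)(C1C=CC=C1)C1C=CC=C1)CCC[C@H](C)CCC[C@H](C)CCCC(C)C)[Zr](Cl)(C1C=CC=C1)C1C=CC=C1 | intermediate
10 | (2E,6R,10R,14R)-2-iodo-6,10,14,18-tetramethylnonadec-2-en-6-ol | C/C(I)=C\CC[C@](C)(O)CCC[C@H](C)CCC[C@H](C)CCCC(C)C | intermediate
11 | diisopropyl squarate | CC(C)OC1=C(OC(C)C)C(=O)C1=O | starting material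
12 | lithium 2,3-diisopropoxy-1-methyl-4-oxocyclobut-2-en-1-olate | [Li]OC1(C)C(OC(C)C)=C(OC(C)C)C1=O | intermediate
13 | 2,3-diisopropoxy-4-methyl-4-(trimethylsilyloxy)cyclobut-2-en-1-one | CC(C)OC1=C(OC(C)C)C(C)(O[Si](C)(C)C)C1=O | intermediate
14 | lithium 2,3-diisopropoxy-1,4-dimethyl-4-(trimethylsilyloxy)cyclobut-2-en-1-olate | CC(C)OC1=C(OC(C)C)C(C)(O[Si](C)(C)C)C1(C)O[Li] | intermediate
15 | 3,4-dimethylcyclobut-3-ene-1,2-dione | CC1=C(C)C(=O)C1=O | intermediate
16 | dilithio derivative of 10 (C2–Li trans to the chain, lithium alkoxide at C6) | [Li]/C(C)=C/CC[C@](C)(O[Li])CCC[C@H](C)CCC[C@H](C)CCCC(C)C | intermediate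
17 | 4-hydroxy-4-[(2E,6R,10R,14R)-6-hydroxy-6,10,14,18-tetramethylnonadec-2-en-2-yl]-2,3-dimethylcyclobut-2-en-1-one | CC1=C(C)C(O)(/C(C)=C/CC[C@](C)(O)CCC[C@H](C)CCC[C@H](C)CCCC(C)C)C1=O | intermediate
18 | hydroxy dienylketene (ketenyl and alkenyl groups cis on the central alkene, hydroxyl outward) | O=C=C(C)/C(C)=C(/O)\C(C)=C\CC[C@](C)(O)CCC[C@H](C)CCC[C@H](C)CCCC(C)C | intermediate
19 | 4-hydroxy-6-[(3R,7R,11R)-3-hydroxy-3,7,11,15-tetramethylhexadecyl]-2,3,5-trimethylcyclohexa-2,4-dien-1-one | CC1=C(C)C(=O)C(CC[C@](C)(O)CCC[C@H](C)CCC[C@H](C)CCCC(C)C)C(C)=C1O | intermediate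
20 | α-tocopherylhydroquinone | Cc1c(C)c(O)c(CC[C@](C)(O)CCC[C@H](C)CCC[C@H](C)CCCC(C)C)c(C)c1O | intermediate
21 | (3'R,7'R,11'R)-α-tocopherylquinone | CC1=C(C)C(=O)C(CC[C@](C)(O)CCC[C@H](C)CCC[C@H](C)CCCC(C)C)=C(C)C1=O | target

**Totals**
- Total step count: 10.
- Longest linear sequence: 8 (steps 1–5, 8, 9, 10).

**Steps most likely to fail**

**Step 8.**
- Risk: the strongly basic dilithio reagent may deprotonate the acidic ring methyl groups of the dione. It may also add to both carbonyl groups, or the iodine–lithium exchange may stay incomplete beside the alkoxide.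
- Fallback: it sets out from 15 and 8 and comes back at 21, and it drops carbanion chemistry altogether.
- ClCo(PPh3)3 in benzene should insert into the C1–C2 bond of 15. This gives the five-membered metallacycle chlorobis(triphenylphosphine)(2,3-dimethylmaleoyl)cobalt(III) F1.
- After chloride abstraction with AgBF4 in MeCN and warming with alkyne 8, F1 should take up the alkyne and reductively eliminate to quinone 21 directly. This is the known maleoylcobalt–alkyne quinone synthesis.
- The six-membered ring still grows out of the same four-membered ring, the symmetric dione again leaves no regiochemical choice, and steps 5 and 8–10 fall away.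

**Step 4.**
- Risk: the Lewis acid may ionise the tertiary C–O bond of the oxetane. That would lead to elimination to a homoallylic alcohol or erosion of configuration instead of SN2 attack at CH2.
- Fallback: it sets out from 3 and comes back at 8, and it replaces the strained ring by an acyclic electrophile with a masked carbinol.
- Selective Appel iodination of the primary hydroxyl (I2, PPh3, imidazole, 0 °C) gives (3R,7R,11R)-1-iodo-3,7,11,15-tetramethylhexadecan-3-ol F2.
- TESOTf/2,6-lutidine then gives its triethylsilyl ether F3.
- Alkylation of 1-propynyllithium with F3 in THF/DMPU gives the silyl-protected alkynol F4.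
- TBAF releases 8.

**Step 9.**
- Risk: at 138 °C the free tertiary carbinol may dehydrate or close onto the electron-rich hydroquinone ring to a chroman. The air-sensitive hydroquinone may also degrade before it is oxidised.
- Fallback: it sets out from 5 and 15 and comes back at 21. It uses the alkynyl variant of the ring expansion, which never passes through a hydroquinone.
- Monolithium acetylide/BF3·OEt2 opens 5 to (5R,9R,13R)-5,9,13,17-tetramethyloctadec-1-yn-5-ol F5.
- Double deprotonation with n-BuLi and addition to 15 gives the 4-alkynyl-4-hydroxycyclobutenone F6.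
- Moore rearrangement in refluxing toluene (ring opening, diradical closure, hydrogen transfer) gives the trisubstituted quinone 2-[(3R,7R,11R)-3-hydroxy-3,7,11,15-tetramethylhexadecyl]-5,6-dimethyl-1,4-benzoquinone F7 at the quinone level.
- The last ring position is methylated by silver/persulfate decarboxylative radical alkylation with acetic acid (AgNO3 cat, (NH4)2S2O8, MeCN/H2O, 70 °C) to give 21.

**Further compounds**
F1 | step 8 | chlorobis(triphenylphosphine)(2,3-dimethylmaleoyl)cobalt(III) (1-cobaltacyclopent-3-ene-2,5-dione) | CC1=C(C)C(=O)[Co-2](Cl)([P+](c2ccccc2)(c2ccccc2)c2ccccc2)([P+](c2ccccc2)(c2ccccc2)c2ccccc2)C1=O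
F2 | step 4 | (3R,7R,11R)-1-iodo-3,7,11,15-tetramethylhexadecan-3-ol | ICC[C@](C)(O)CCC[C@H](C)CCC[C@H](C)CCCC(C)C
F3 | step 4 | triethyl{[(3R,7R,11R)-1-iodo-3,7,11,15-tetramethylhexadecan-3-yl]oxy}silane | ICC[C@](C)(O[Si](CC)(CC)CC)CCC[C@H](C)CCC[C@H](C)CCCC(C)C
F4 | step 4 | triethyl{[(6R,10R,14R)-6,10,14,18-tetramethylnonadec-2-yn-6-yl]oxy}silane | CC#CCC[C@](C)(O[Si](CC)(CC)CC)CCC[C@H](C)CCC[C@H](C)CCCC(C)C
F5 | step 9 | (5R,9R,13R)-5,9,13,17-tetramethyloctadec-1-yn-5-ol | C#CCC[C@](C)(O)CCC[C@H](C)CCC[C@H](C)CCCC(C)C
F6 | step 9 | 4-hydroxy-4-[(5R,9R,13R)-5-hydroxy-5,9,13,17-tetramethyloctadec-1-yn-1-yl]-2,3-dimethylcyclobut-2-en-1-one | CC1=C(C)C(O)(C#CCC[C@](C)(O)CCC[C@H](C)CCC[C@H](C)CCCC(C)C)C1=O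
F7 | step 9 | 2-[(3R,7R,11R)-3-hydroxy-3,7,11,15-tetramethylhexadecyl]-5,6-dimethyl-1,4-benzoquinone | CC1=C(C)C(=O)C(CC[C@](C)(O)CCC[C@H](C)CCC[C@H](C)CCCC(C)C)=CC1=O
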